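The earlier runs and the new flask come from a simulation for an exercise.

The flask had 0.0500 M of J to spare, by which I meant the J charged less the D charged. In larch and elm Q rose and then fell back while G recovered, so I took D to consume J one for one. In the flask D was charged in the smaller amount, which makes it the limiting reagent of that loss, and its balance gives the J the exchange keeps.

| flask | G | J | D | remark | time |
|---|---|---|---|---|---|
| larch | 0.050 M | 1 equiv | 0.050 M | run made earlier |  |
| ash | 0.20 M | 1 equiv | 0.050 M | run made earlier |  |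
| elm | 0.10 M | 1 equiv | 0.075 M | run made earlier |  |
| flask | 0.10 M | 1.00 equiv | 0.0500 M |  | 50 min |

| run | time / min | Q / % | G / % |
|---|---|---|---|
| larch | 0.667 | 12.8 | 85.5 |
| larch | 2.00 | 19.9 | 74.1 |
| larch | 5.00 | 23.5 | 71.4 |
| larch | 12.0 | 19.8 | 76.8 |
| larch | 30.0 | 13.6 | 83.0 |
| ash | 0.667 | 23.7 | 66.8 |
| ash | 2.00 | 26.1 | 63.9 |
| ash | 5.00 | 24.3 | 65.4 |
| ash | 12.0 | 24.7 | 66.3 |
| ash | 30.0 | 24.0 | 66.8 |
| elm | 0.667 | 17.2 | 77.4 |
| elm | 2.00 | 23.7 | 69.1 |
| elm | 5.00 | 22.8 | 73.4 |
| elm | 12.0 | 19.1 | 76.3 |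
| elm | 30.0 | 15.9 | 80.1 |

(readings scatter by 0.5 percentage points)

- time, not beyond 50 min, at which the flask holds most Q
- the amount of Q, in percent of the G charged, at that time

The first setting was G at one equivalent of J, with D held. By hand, more G raises the spare J from 0 M in larch to 0.150 M in ash, so late Q should stand higher in ash, and at 30.0 min the readings were 13.6 % and 24.0 %. The second setting was D at the flask's G. Elm's larger D cuts the spare J to 0.0250 M, half of the flask's, and elm read 15.9 % at that time.

The flask's spare J lies between elm's and ash's, so I reckoned its peak as the mean of their highest readings, 24.9 %, near 2.00 min. The forecast gave 25 % at 3 min, a later time than mine, and rested on “a slower side reaction in which D irreversibly removes free J”.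

The flask gave 25.3 % at 2.75 min.

    G + J ⇌ X + Q (K = 0.550, k = 0.100 M⁻¹ s⁻¹)
    Q + J ⇌ X + Z (K = 0.400, k = 0.250 M⁻¹ s⁻¹)
    Z + J ⇌ X + E (K = 0.590, k = 0.0370 M⁻¹ s⁻¹)
    D + J → L (k = 0.110 M⁻¹ s⁻¹)

In the flask the half-life of D by its step with J was 3.3 min at 2.05 min, shorter than the 50 min allowed, and at that limit D stood at 0.140 % of its charge, Q at 20.8 %, and free J plus the leaving ligand X at 0.0501 M, against 0.0500 M reckoned. In the neighbour flask, charged with 1.70 equiv of J, D stood at 0 %, the spare J reckons to 0.120 M, free J plus X came to 0.120 M, and Q stood at 27.9 %.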